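**Plan**

Numbering: ring carbons C1–C10 (C1 ketone, C3 carbinol, C4=C5 alkene, C6 lactone carbinol, C7 ring fusion, C8 ester carbinol, C10 tertiary carbinol), lactone carbons C11 (=C13H2) and C12, methyls C14 on C10 and C15 on C4.
Retrosynthesis: the lactone is opened first at O–C6 and C11–C12 (CO2 leaves), then the ten-membered ring at C5–C6, then the chain at C2–C3 and at C7–C8, leaving a six-carbon ketoaldehyde (C8–C10, C1, C2, C14), a four-carbon propargylic mesylate (C6, C7, C11, C13), a four-carbon (Z)-iodoenal (C3–C5, C15) and 3-methylbutanoic acid.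
Forward: an allenylindium addition joins mesylate and ketoaldehyde (C7–C8), a boron aldol adds the iodoenal (C2–C3), a Nozaki–Hiyama–Kishi reaction closes the ten-membered ring (C5–C6), and the lactone ring is made last from CO2.
Enabling feature: C6 is a secondary allylic carbon (next to C4=C5) lying 1,3 to the vinylic carbon C11 on C7, so an alkenylcopper at C11 can take up CO2 and the resulting carboxylate reaches C6 through a five-membered transition state and displaces chloride.
Stereochemistry: C10 from a copper bis(oxazoline) Mukaiyama aldol; C7 from the (R)-mesylate (L-glyceraldehyde pool); C8 by anti addition then Mitsunobu inversion; C3 from the chiral boron enolate; C6 by Felkin–Anh ring closure followed by two SN2 inversions (chloride, then carboxylate); the 4Z alkene from a (Z)-alkenyl iodide.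

Key step: step 20

Remark: butane-2,3-dione is assumed to bind the copper catalyst as the same five-membered chelate that pyruvate esters form, so the (R,R)-ligand is chosen for the (R)-carbinol; the sense of the boron aldol in step 13 is likewise assigned by analogy with simpler methyl ketones.

**Route**

Step 1
Reactants: 1 S-ethyl ethanethioate
Product: 3 [1-(ethylsulfanyl)ethenyl]oxy(trimethyl)silane, via lithium enolate 2 (not isolated)
Conditions: LiN(iPr)2, THF, −78 °C; then Me3SiCl, −78 °C → rt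
Reagents that add atoms: chlorotrimethylsilane, C[Si](C)(C)Cl
Why: Kinetic deprotonation of the thioester and O-silylation of its lithium enolate should give the silyl ketene thioacetal (enol silane formation).

Step 2
Reactants: 3 [1-(ethylsulfanyl)ethenyl]oxy(trimethyl)silane, 4 butane-2,3-dione
Product: 6 S-ethyl (3R)-3-hydroxy-3-methyl-4-oxopentanethioate, via silyl ether 5 (not isolated)
Conditions: Cu(OTf)2 (10 mol%), (R,R)-2,2′-isopropylidenebis(4-tert-butyl-2-oxazoline) (11 mol%), THF, −78 °C; then 1 M HCl, rt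
Reagents that add atoms: none
Why: Catalytic enantioselective Mukaiyama aldol: the diketone chelates square-planar divalent copper, the tert-butyl groups shield one carbonyl face, and the enol silane should add to the open face to set C10 as (R), the silyl ether being cleaved on acidic work-up.

Step 3
Reactants: 6 S-ethyl (3R)-3-hydroxy-3-methyl-4-oxopentanethioate
Product: 7 S-ethyl (3R)-3-methyl-4-oxo-3-(triethylsilyloxy)pentanethioate
Conditions: Et3SiOTf, 2,6-lutidine, CH2Cl2, −78 → 0 °C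
Reagents that add atoms: triethylsilyl trifluoromethanesulfonate, CC[Si](CC)(CC)OS(=O)(=O)C(F)(F)F
Why: A silyl triflate with a hindered base silylates the tertiary α-ketol without enolising the ketone (silyl ether protection).

Step 4
Reactants: 7 S-ethyl (3R)-3-methyl-4-oxo-3-(triethylsilyloxy)pentanethioate
Product: 8 (3R)-3-methyl-4-oxo-3-(triethylsilyloxy)pentanal
Conditions: Et3SiH, Pd/C (10 wt%), acetone, rt
Reagents that add atoms: none
Why: Fukuyama reduction stops at the aldehyde and leaves the ketone and silyl ether alone; the γ-keto aldehyde should be used at once and kept away from base.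

Step 5
Reactants: 9 (4S)-2,2-dimethyl-1,3-dioxolane-4-carbaldehyde
Product: 10 (4R)-4-ethynyl-2,2-dimethyl-1,3-dioxolane
Conditions: MeC(O)C(N2)P(O)(OMe)2, K2CO3, MeOH, 0 °C → rt
Reagents that add atoms: dimethyl (1-diazo-2-oxopropyl)phosphonate, CC(=O)C(=[N+]=[N-])P(=O)(OC)OC
Why: Seyferth–Gilbert homologation with the Ohira–Bestmann reagent turns the aldehyde into the terminal alkyne (C11≡C13) without touching the stereocenter that becomes C7.

Step 6
Reactants: 10 (4R)-4-ethynyl-2,2-dimethyl-1,3-dioxolane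
Product: 11 (2R)-but-3-yne-1,2-diol
Conditions: AcOH/H2O (4:1), 40 °C
Reagents that add atoms: none
Why: Mild aqueous acid hydrolyses the acetonide (acetal hydrolysis) and leaves the propargylic stereocenter intact.

Step 7
Reactants: 11 (2R)-but-3-yne-1,2-diol
Product: 12 (2R)-1-(triethylsilyloxy)but-3-yn-2-ol
Conditions: Et3SiCl (1.05 equiv), imidazole, CH2Cl2, −40 °C
Reagents that add atoms: chlorotriethylsilane, CC[Si](Cl)(CC)CC
Why: At low temperature the silyl chloride should react at the primary hydroxyl only (selective silylation).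

Step 8
Reactants: 12 (2R)-1-(triethylsilyloxy)but-3-yn-2-ol
Product: 13 (2R)-1-(triethylsilyloxy)but-3-yn-2-yl methanesulfonate
Conditions: MsCl, Et3N, CH2Cl2, −78 → 0 °C
Reagents that add atoms: methanesulfonyl chloride, CS(=O)(=O)Cl
Why: Sulfonylation at oxygen activates the propargylic carbinol with retention (mesylation).

Step 9
Reactants: 14 prop-2-yn-1-ol
Product: 16 (2Z)-3-iodo-2-methylprop-2-en-1-ol, via alkenylmagnesium 15 (not isolated)
Conditions: MeMgBr (2.5 equiv), CuI (10 mol%), THF, −10 °C → rt; then I2, −78 → 0 °C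
Reagents that add atoms: methylmagnesium bromide, C[Mg]Br; iodine, II
Why: Copper-catalysed carbomagnesiation of the propargylic alkoxide places magnesium cis to the CH2O group through a five-membered chelate, and iodinolysis with retention should give the (Z)-iodide that fixes the C4=C5 geometry.

Step 10
Reactants: 16 (2Z)-3-iodo-2-methylprop-2-en-1-ol
Product: 17 (2Z)-3-iodo-2-methylprop-2-enal
Conditions: MnO2, CH2Cl2, rt, dark; used at once
Reagents that add atoms: none
Why: Neutral allylic oxidation with MnO2 should give the enal without isomerising the alkene.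

Step 11
Reactants: 8 (3R)-3-methyl-4-oxo-3-(triethylsilyloxy)pentanal, 13 (2R)-1-(triethylsilyloxy)but-3-yn-2-yl methanesulfonate
Product: 18 (3R,5S,6S)-6-ethynyl-5-hydroxy-3-methyl-3,7-bis(triethylsilyloxy)heptan-2-one
Conditions: Pd(dppf)Cl2 (5 mol%), InI (1.5 equiv), THF/HMPA (3:1), rt
Reagents that add atoms: none
Why: Palladium-catalysed, InI-mediated propargylation: zerovalent palladium displaces the mesylate anti (SN2′), the allenylindium adds to the aldehyde (not the hindered ketone) through a cyclic SE2′ transition state, so C7 should form with net inversion of the mesylate carbon and C8 anti to it.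

Step 12
Reactants: 18 (3R,5S,6S)-6-ethynyl-5-hydroxy-3-methyl-3,7-bis(triethylsilyloxy)heptan-2-one, 19 3-methylbutanoic acid
Product: 20 (2S,3R,5R)-2-ethynyl-5-methyl-6-oxo-1,5-bis(triethylsilyloxy)heptan-3-yl 3-methylbutanoate
Conditions: PPh3, DIAD, toluene, 0 °C → rt
Reagents that add atoms: none
Why: Mitsunobu esterification installs the isovalerate and inverts C8 in the same SN2 event, converting the anti adduct into the syn C7/C8 relation of the target.

Step 13
Reactants: 20 (2S,3R,5R)-2-ethynyl-5-methyl-6-oxo-1,5-bis(triethylsilyloxy)heptan-3-yl 3-methylbutanoate, 17 (2Z)-3-iodo-2-methylprop-2-enal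
Product: 22 (2S,3R,5R,8R,9Z)-2-ethynyl-8-hydroxy-10-iodo-5,9-dimethyl-6-oxo-1,5-bis(triethylsilyloxy)dec-9-en-3-yl 3-methylbutanoate, via boron enolate 21 (not isolated)
Conditions: (−)-Ipc2BCl, Et3N, Et2O, −78 → 0 °C; then 17, −78 → −20 °C; then MeOH, pH 7 buffer, H2O2, 0 °C
Reagents that add atoms: none
Why: Boron aldol of a methyl ketone: only the C2 methyl can enolise, and the isopinocampheyl groups should steer the enolate to the Re face of the enal to give the (R)-carbinol at C3 (reagent control).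

Step 14
Reactants: 22 (2S,3R,5R,8R,9Z)-2-ethynyl-8-hydroxy-10-iodo-5,9-dimethyl-6-oxo-1,5-bis(triethylsilyloxy)dec-9-en-3-yl 3-methylbutanoate
Product: 23 (2S,3R,5R,8R,9Z)-8-(tert-butyldimethylsilyloxy)-2-ethynyl-10-iodo-5,9-dimethyl-6-oxo-1,5-bis(triethylsilyloxy)dec-9-en-3-yl 3-methylbutanoate
Conditions: tBuMe2SiOTf, 2,6-lutidine, CH2Cl2, −78 °C
Reagents that add atoms: tert-butyldimethylsilyl trifluoromethanesulfonate, CC(C)(C)[Si](C)(C)OS(=O)(=O)C(F)(F)F
Why: Silylation of the β-hydroxy ketone at low temperature blocks retro-aldol and keeps the C3 oxygen from attacking C6 later (silyl ether protection).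

Step 15
Reactants: 23 (2S,3R,5R,8R,9Z)-8-(tert-butyldimethylsilyloxy)-2-ethynyl-10-iodo-5,9-dimethyl-6-oxo-1,5-bis(triethylsilyloxy)dec-9-en-3-yl 3-methylbutanoate
Product: 24 (2S,3R,5R,8R,9Z)-8-(tert-butyldimethylsilyloxy)-2-ethynyl-1-hydroxy-10-iodo-5,9-dimethyl-6-oxo-5-(triethylsilyloxy)dec-9-en-3-yl 3-methylbutanoate
Conditions: PPTS (cat.), MeOH/CH2Cl2 (1:4), 0 °C
Reagents that add atoms: none
Why: Mild acid methanolysis should remove the primary triethylsilyl ether much faster than the tertiary triethylsilyl and secondary tert-butyldimethylsilyl ethers (selective desilylation).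

Step 16
Reactants: 24 (2S,3R,5R,8R,9Z)-8-(tert-butyldimethylsilyloxy)-2-ethynyl-1-hydroxy-10-iodo-5,9-dimethyl-6-oxo-5-(triethylsilyloxy)dec-9-en-3-yl 3-methylbutanoate
Product: 25 (2R,3R,5R,8R,9Z)-8-(tert-butyldimethylsilyloxy)-2-ethynyl-10-iodo-5,9-dimethyl-1,6-dioxo-5-(triethylsilyloxy)dec-9-en-3-yl 3-methylbutanoate
Conditions: Dess–Martin periodinane, NaHCO3, CH2Cl2, 0 °C; crude aldehyde used directly
Reagents that add atoms: none
Why: Buffered Dess–Martin oxidation is base-free, so the acidic C7 hydrogen and the β-acyloxy group of the aldehyde should survive.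

Step 17
Reactants: 25 (2R,3R,5R,8R,9Z)-8-(tert-butyldimethylsilyloxy)-2-ethynyl-10-iodo-5,9-dimethyl-1,6-dioxo-5-(triethylsilyloxy)dec-9-en-3-yl 3-methylbutanoate
Product: 26 (1R,2S,3R,4Z,6R,9R)-6-(tert-butyldimethylsilyloxy)-2-ethynyl-3-hydroxy-5,9-dimethyl-8-oxo-9-(triethylsilyloxy)cyclodec-4-en-1-yl 3-methylbutanoate
Conditions: CrCl2 (8 equiv), NiCl2 (2 mol%), DMSO/THF (3:1), rt, 2 mM, slow addition of 25
Reagents that add atoms: none
Why: Nozaki–Hiyama–Kishi macrocyclisation: the (Z)-alkenylchromium adds to the aldehyde only, closing the ten-membered ring at C5–C6 with the cis alkene already in place, and Felkin–Anh attack anti to the C8 branch should give the 6R alcohol.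

Step 18
Reactants: 26 (1R,2S,3R,4Z,6R,9R)-6-(tert-butyldimethylsilyloxy)-2-ethynyl-3-hydroxy-5,9-dimethyl-8-oxo-9-(triethylsilyloxy)cyclodec-4-en-1-yl 3-methylbutanoate
Product: 27 (1R,2S,3R,4Z,6R,9R)-6-(tert-butyldimethylsilyloxy)-3-hydroxy-5,9-dimethyl-8-oxo-2-[1-(4,4,5,5-tetramethyl-1,3,2-dioxaborolan-2-yl)ethenyl]-9-(triethylsilyloxy)cyclodec-4-en-1-yl 3-methylbutanoate
Conditions: B2pin2 (1.1 equiv), CuCl (5 mol%), 1,3-dimesityl-4,5-dihydroimidazolium chloride (5 mol%), NaOtBu (10 mol%), MeOH (2 equiv), THF, −15 °C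
Reagents that add atoms: bis(pinacolato)diboron, CC1(C)OB(OC1(C)C)B1OC(C)(C)C(C)(C)O1
Why: Copper-catalysed protoboration of a terminal alkyne: with an N-aryl carbene ligand and oxygen substituents flanking the alkyne, boron should go to the internal carbon C11 and methanol protonates the alkenylcopper, giving the 1,1-disubstituted alkenylboronate.

Step 19
Reactants: 27 (1R,2S,3R,4Z,6R,9R)-6-(tert-butyldimethylsilyloxy)-3-hydroxy-5,9-dimethyl-8-oxo-2-[1-(4,4,5,5-tetramethyl-1,3,2-dioxaborolan-2-yl)ethenyl]-9-(triethylsilyloxy)cyclodec-4-en-1-yl 3-methylbutanoate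
Product: 28 (1R,2R,3S,4Z,6R,9R)-6-(tert-butyldimethylsilyloxy)-3-chloro-5,9-dimethyl-8-oxo-2-[1-(4,4,5,5-tetramethyl-1,3,2-dioxaborolan-2-yl)ethenyl]-9-(triethylsilyloxy)cyclodec-4-en-1-yl 3-methylbutanoate
Conditions: PPh3, Cl3CC(O)CCl3, CH2Cl2, −20 → 0 °C
Reagents that add atoms: hexachloroacetone, O=C(C(Cl)(Cl)Cl)C(Cl)(Cl)Cl
Why: Appel-type chlorination with PPh3 and hexachloroacetone converts secondary allylic alcohols into chlorides by SN2 with inversion and without allylic transposition, so C6 should become the (S)-chloride.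

Step 20
Reactants: 28 (1R,2R,3S,4Z,6R,9R)-6-(tert-butyldimethylsilyloxy)-3-chloro-5,9-dimethyl-8-oxo-2-[1-(4,4,5,5-tetramethyl-1,3,2-dioxaborolan-2-yl)ethenyl]-9-(triethylsilyloxy)cyclodec-4-en-1-yl 3-methylbutanoate
Product: 30 (3aR,4R,6R,9R,10Z,11aR)-9-(tert-butyldimethylsilyloxy)-6,10-dimethyl-3-methylidene-2,7-dioxo-6-(triethylsilyloxy)-2,3,3a,4,5,6,7,8,9,11a-decahydrocyclodeca[b]furan-4-yl 3-methylbutanoate, via caesium carboxylate 29 (not isolated)
Conditions: (IPr)CuCl (10 mol%; IPr = 1,3-bis(2,6-diisopropylphenyl)imidazol-2-ylidene), CsF (3 equiv), CO2 (1 atm), DMF, 50 °C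
Reagents that add atoms: carbon dioxide, O=C=O
Why: Fluoride turns the alkenylboronate into a borate that passes its C11 alkenyl group to monovalent copper, CO2 inserts into the Cu–C11 bond (C11–C12), and the copper carboxylate is released as caesium salt 29. The first half is the copper-catalysed carboxylation of alkenylboronic esters with CO2, the second the displacement of a secondary halide by a caesium carboxylate. The carboxylate oxygen attacks C6 from the face opposite to chlorine in a 5-exo-tet closure of the lactone ring (O–C6), which the anti arrangement of C6–Cl and C7–C11 in the extended C5–C6–C7–C8 segment of the ten-membered ring allows. C6 is the only stereocenter formed, and it follows from inversion of the (6S)-chloride, so the lactone oxygen should end on the face that the hydroxyl of 26 occupied. The step needs CO2 capture to outrun attack of the alkenylcopper on the allylic chloride and needs SN2 to beat SN2′; the CO2 atmosphere and the strain of the alternative carbocycles should secure the first, and the second follows because attack at tertiary C4 would require a seven-membered ring. The C3 oxygen stays silylated so that it cannot close a dihydrofuran onto C6.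

Step 21
Reactants: 30 (3aR,4R,6R,9R,10Z,11aR)-9-(tert-butyldimethylsilyloxy)-6,10-dimethyl-3-methylidene-2,7-dioxo-6-(triethylsilyloxy)-2,3,3a,4,5,6,7,8,9,11a-decahydrocyclodeca[b]furan-4-yl 3-methylbutanoate
Product: 31 (3aR,4R,6R,9R,10Z,11aR)-6,9-dihydroxy-6,10-dimethyl-3-methylidene-2,7-dioxo-2,3,3a,4,5,6,7,8,9,11a-decahydrocyclodeca[b]furan-4-yl 3-methylbutanoate
Conditions: HF·pyridine, pyridine, THF, 0 °C → rt
Reagents that add atoms: none
Why: Buffered fluoride cleaves the secondary tert-butyldimethylsilyl and tertiary triethylsilyl ethers under mildly acidic conditions that should leave the α-methylene lactone, the ester and the β-hydroxy ketone intact (desilylation).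

**Compound list**

1 | S-ethyl ethanethioate | CC(=O)SCC | starting material
2 | lithium 1-(ethylsulfanyl)ethenolate | [Li]OC(=C)SCC | intermediate
3 | [1-(ethylsulfanyl)ethenyl]oxy(trimethyl)silane | C=C(O[Si](C)(C)C)SCC | intermediate
4 | butane-2,3-dione | CC(=O)C(C)=O | starting material
5 | S-ethyl (3R)-3-methyl-4-oxo-3-(trimethylsilyloxy)pentanethioate | CC(=O)[C@](C)(O[Si](C)(C)C)CC(=O)SCC | intermediate
6 | S-ethyl (3R)-3-hydroxy-3-methyl-4-oxopentanethioate | CC(=O)[C@](C)(O)CC(=O)SCC | intermediate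
7 | S-ethyl (3R)-3-methyl-4-oxo-3-(triethylsilyloxy)pentanethioate | CC(=O)[C@](C)(O[Si](CC)(CC)CC)CC(=O)SCC | intermediate
8 | (3R)-3-methyl-4-oxo-3-(triethylsilyloxy)pentanal | CC(=O)[C@](C)(O[Si](CC)(CC)CC)CC=O | intermediate
9 | (4S)-2,2-dimethyl-1,3-dioxolane-4-carbaldehyde | O=C[C@@H]1COC(C)(C)O1 | starting material
10 | (4R)-4-ethynyl-2,2-dimethyl-1,3-dioxolane | C#C[C@@H]1COC(C)(C)O1 | intermediate
11 | (2R)-but-3-yne-1,2-diol | C#C[C@@H](O)CO | intermediate
12 | (2R)-1-(triethylsilyloxy)but-3-yn-2-ol | C#C[C@@H](O)CO[Si](CC)(CC)CC | intermediate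
13 | (2R)-1-(triethylsilyloxy)but-3-yn-2-yl methanesulfonate | C#C[C@@H](OS(C)(=O)=O)CO[Si](CC)(CC)CC | intermediate
14 | prop-2-yn-1-ol | C#CCO | starting material
15 | bromomagnesium (2Z)-3-(bromomagnesio)-2-methylprop-2-en-1-olate | Br[Mg]OC/C(C)=C\[Mg]Br | intermediate
16 | (2Z)-3-iodo-2-methylprop-2-en-1-ol | OC/C(C)=C\I | intermediate
17 | (2Z)-3-iodo-2-methylprop-2-enal | O=C/C(C)=C\I | intermediate
18 | (3R,5S,6S)-6-ethynyl-5-hydroxy-3-methyl-3,7-bis(triethylsilyloxy)heptan-2-one | CC(=O)[C@](C)(O[Si](CC)(CC)CC)C[C@H](O)[C@@H](C#C)CO[Si](CC)(CC)CC | intermediate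
19 | 3-methylbutanoic acid | CC(C)CC(=O)O | starting material
20 | (2S,3R,5R)-2-ethynyl-5-methyl-6-oxo-1,5-bis(triethylsilyloxy)heptan-3-yl 3-methylbutanoate | CC(=O)[C@](C)(O[Si](CC)(CC)CC)C[C@@H](OC(=O)CC(C)C)[C@@H](C#C)CO[Si](CC)(CC)CC | intermediate
21 | diisopinocampheylboron enolate of 20 (O-boron enolate at C1=C2) | C=C(OB([C@@H]1C[C@@H]2C[C@H]([C@H]1C)C2(C)C)[C@@H]1C[C@@H]2C[C@H]([C@H]1C)C2(C)C)[C@](C)(O[Si](CC)(CC)CC)C[C@@H](OC(=O)CC(C)C)[C@@H](C#C)CO[Si](CC)(CC)CC | intermediate
22 | (2S,3R,5R,8R,9Z)-2-ethynyl-8-hydroxy-10-iodo-5,9-dimethyl-6-oxo-1,5-bis(triethylsilyloxy)dec-9-en-3-yl 3-methylbutanoate | I/C=C(/C)[C@H](O)CC(=O)[C@](C)(O[Si](CC)(CC)CC)C[C@@H](OC(=O)CC(C)C)[C@@H](C#C)CO[Si](CC)(CC)CC | intermediate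
23 | (2S,3R,5R,8R,9Z)-8-(tert-butyldimethylsilyloxy)-2-ethynyl-10-iodo-5,9-dimethyl-6-oxo-1,5-bis(triethylsilyloxy)dec-9-en-3-yl 3-methylbutanoate | I/C=C(/C)[C@H](O[Si](C)(C)C(C)(C)C)CC(=O)[C@](C)(O[Si](CC)(CC)CC)C[C@@H](OC(=O)CC(C)C)[C@@H](C#C)CO[Si](CC)(CC)CC | intermediate
24 | (2S,3R,5R,8R,9Z)-8-(tert-butyldimethylsilyloxy)-2-ethynyl-1-hydroxy-10-iodo-5,9-dimethyl-6-oxo-5-(triethylsilyloxy)dec-9-en-3-yl 3-methylbutanoate | I/C=C(/C)[C@H](O[Si](C)(C)C(C)(C)C)CC(=O)[C@](C)(O[Si](CC)(CC)CC)C[C@@H](OC(=O)CC(C)C)[C@@H](C#C)CO | intermediate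
25 | (2R,3R,5R,8R,9Z)-8-(tert-butyldimethylsilyloxy)-2-ethynyl-10-iodo-5,9-dimethyl-1,6-dioxo-5-(triethylsilyloxy)dec-9-en-3-yl 3-methylbutanoate | I/C=C(/C)[C@H](O[Si](C)(C)C(C)(C)C)CC(=O)[C@](C)(O[Si](CC)(CC)CC)C[C@@H](OC(=O)CC(C)C)[C@@H](C#C)C=O | intermediate
26 | (1R,2S,3R,4Z,6R,9R)-6-(tert-butyldimethylsilyloxy)-2-ethynyl-3-hydroxy-5,9-dimethyl-8-oxo-9-(triethylsilyloxy)cyclodec-4-en-1-yl 3-methylbutanoate | O[C@@H]1/C=C(/C)[C@H](O[Si](C)(C)C(C)(C)C)CC(=O)[C@](C)(O[Si](CC)(CC)CC)C[C@@H](OC(=O)CC(C)C)[C@H]1C#C | intermediate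
27 | (1R,2S,3R,4Z,6R,9R)-6-(tert-butyldimethylsilyloxy)-3-hydroxy-5,9-dimethyl-8-oxo-2-[1-(4,4,5,5-tetramethyl-1,3,2-dioxaborolan-2-yl)ethenyl]-9-(triethylsilyloxy)cyclodec-4-en-1-yl 3-methylbutanoate | O[C@@H]1/C=C(/C)[C@H](O[Si](C)(C)C(C)(C)C)CC(=O)[C@](C)(O[Si](CC)(CC)CC)C[C@@H](OC(=O)CC(C)C)[C@H]1C(=C)B2OC(C)(C)C(C)(C)O2 | intermediate
28 | (1R,2R,3S,4Z,6R,9R)-6-(tert-butyldimethylsilyloxy)-3-chloro-5,9-dimethyl-8-oxo-2-[1-(4,4,5,5-tetramethyl-1,3,2-dioxaborolan-2-yl)ethenyl]-9-(triethylsilyloxy)cyclodec-4-en-1-yl 3-methylbutanoate | Cl[C@H]1/C=C(/C)[C@H](O[Si](C)(C)C(C)(C)C)CC(=O)[C@](C)(O[Si](CC)(CC)CC)C[C@@H](OC(=O)CC(C)C)[C@H]1C(=C)B2OC(C)(C)C(C)(C)O2 | intermediate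
29 | caesium 2-[(1R,2S,3Z,5R,8R,10R)-5-(tert-butyldimethylsilyloxy)-2-chloro-4,8-dimethyl-10-(3-methylbutanoyloxy)-7-oxo-8-(triethylsilyloxy)cyclodec-3-en-1-yl]prop-2-enoate | Cl[C@H]1/C=C(/C)[C@H](O[Si](C)(C)C(C)(C)C)CC(=O)[C@](C)(O[Si](CC)(CC)CC)C[C@@H](OC(=O)CC(C)C)[C@H]1C(=C)C(=O)[O-].[Cs+] | intermediate
30 | (3aR,4R,6R,9R,10Z,11aR)-9-(tert-butyldimethylsilyloxy)-6,10-dimethyl-3-methylidene-2,7-dioxo-6-(triethylsilyloxy)-2,3,3a,4,5,6,7,8,9,11a-decahydrocyclodeca[b]furan-4-yl 3-methylbutanoate | C=C1C(=O)O[C@@H]2/C=C(/C)[C@H](O[Si](C)(C)C(C)(C)C)CC(=O)[C@](C)(O[Si](CC)(CC)CC)C[C@@H](OC(=O)CC(C)C)[C@@H]12 | intermediate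
31 | (3aR,4R,6R,9R,10Z,11aR)-6,9-dihydroxy-6,10-dimethyl-3-methylidene-2,7-dioxo-2,3,3a,4,5,6,7,8,9,11a-decahydrocyclodeca[b]furan-4-yl 3-methylbutanoate (CNP0406522.1) | C=C1C(=O)O[C@@H]2/C=C(/C)[C@H](O)CC(=O)[C@](C)(O)C[C@@H](OC(=O)CC(C)C)[C@@H]12 | target

**Count and risks**

Total step count: 21. Longest linear sequence: 15 steps (steps 1–4 then 11–21; the branch through steps 5–8 is equally long).

Step 20. The allylic chloride may be consumed before lactonisation, by fluoride-induced elimination or by attack of the alkenylcopper on the allylic system, and the boronate may protodeboronate. The fallback sets out from alcohol 27 and comes back at lactone 30. Methyl chloroformate and pyridine convert 27 into the C6 methyl carbonate F1, which keeps the configuration of 27 and is inert to fluoride and to alkenylcopper. The same copper-catalysed carboxylation (CsF, CO2, DMF) and mild acidification give the acrylic acid F2. Pd(PPh3)4 and Et3N in THF then ionise the allylic carbonate with inversion, and the tethered carboxylate attacks C6 of the allylpalladium from the face opposite to the metal, so the lactone should form with overall retention.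

Step 17. Ring closure may be slower than epimerisation or β-elimination of the α-ethynyl aldehyde, and facial selectivity in the addition may be poor. The fallback answers the selectivity problem; it sets out from aldehyde 25 and comes back at 30. The C6-epimeric alcohol F3 formed beside 26 is carried on separately: protoboration as in step 18 gives the boronate F4, copper-catalysed carboxylation with no leaving group at C6 gives the hydroxy acid F5, and a Mitsunobu lactonisation (PPh3, DIAD, THF) closes the O–C6 bond with inversion. Both C6 epimers then converge on 30.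

Step 12. Substitution at the hindered C8 may lose to elimination toward the conjugated enyne or stall. The fallback sets C8 directly; it sets out from aldehyde 8 and comes back at ester 20. Commercial (4R)-2,2-dimethyl-1,3-dioxolane-4-carbaldehyde is taken through the conditions of steps 5 to 8 to the alkyne F6, the diol F7, the silyl ether F8 and the (S)-mesylate F9. Bu3SnLi with CuBr·SMe2 displaces the mesylate in an anti SN2′ sense to give the allenylstannane F10. Its BF3·OEt2-promoted addition to 8 at −78 °C through an open transition state (anti SE2′) should give the syn homopropargylic alcohol F11, with C7 and C8 both as in the target. 3-Methylbutanoyl chloride, pyridine and DMAP then give 20 with no inversion at C8.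

**Further compounds**

F1 | step 20 | C6 methyl carbonate of 27 | COC(=O)O[C@@H]1/C=C(/C)[C@H](O[Si](C)(C)C(C)(C)C)CC(=O)[C@](C)(O[Si](CC)(CC)CC)C[C@@H](OC(=O)CC(C)C)[C@H]1C(=C)B2OC(C)(C)C(C)(C)O2
F2 | step 20 | 2-substituted acrylic acid from F1 (CO2H in place of the boronate) | COC(=O)O[C@@H]1/C=C(/C)[C@H](O[Si](C)(C)C(C)(C)C)CC(=O)[C@](C)(O[Si](CC)(CC)CC)C[C@@H](OC(=O)CC(C)C)[C@H]1C(=C)C(=O)O
F3 | step 17 | C6 epimer of 26 | O[C@H]1/C=C(/C)[C@H](O[Si](C)(C)C(C)(C)C)CC(=O)[C@](C)(O[Si](CC)(CC)CC)C[C@@H](OC(=O)CC(C)C)[C@H]1C#C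
F4 | step 17 | C6 epimer of 27 | O[C@H]1/C=C(/C)[C@H](O[Si](C)(C)C(C)(C)C)CC(=O)[C@](C)(O[Si](CC)(CC)CC)C[C@@H](OC(=O)CC(C)C)[C@H]1C(=C)B2OC(C)(C)C(C)(C)O2
F5 | step 17 | hydroxy acid from F4 (CO2H in place of the boronate) | O[C@H]1/C=C(/C)[C@H](O[Si](C)(C)C(C)(C)C)CC(=O)[C@](C)(O[Si](CC)(CC)CC)C[C@@H](OC(=O)CC(C)C)[C@H]1C(=C)C(=O)O
F6 | step 12 | (4S)-4-ethynyl-2,2-dimethyl-1,3-dioxolane | C#C[C@H]1COC(C)(C)O1
F7 | step 12 | (2S)-but-3-yne-1,2-diol | C#C[C@H](O)CO
F8 | step 12 | (2S)-1-(triethylsilyloxy)but-3-yn-2-ol | C#C[C@H](O)CO[Si](CC)(CC)CC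
F9 | step 12 | (2S)-1-(triethylsilyloxy)but-3-yn-2-yl methanesulfonate | C#C[C@H](OS(C)(=O)=O)CO[Si](CC)(CC)CC
F10 | step 12 | tributyl[(P)-4-(triethylsilyloxy)buta-1,2-dien-1-yl]stannane | CCCC[Sn](CCCC)(CCCC)C=[C@@]=CCO[Si](CC)(CC)CC
F11 | step 12 | (3R,5R,6S)-6-ethynyl-5-hydroxy-3-methyl-3,7-bis(triethylsilyloxy)heptan-2-one | CC(=O)[C@](C)(O[Si](CC)(CC)CC)C[C@@H](O)[C@@H](C#C)CO[Si](CC)(CC)CC
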